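## Retrosynthetic overview

- **Feature:** the 4-hydroxybenzoate ring (Ar-C1 carboxyl, Ar-C3 carrying benzylic C1, Ar-C4 hydroxyl) spans C1 and the C14 ester oxygen meta-wise. Arene plus 15-membered lactone are therefore the [4+2] adduct of a 2-alkyl-1-methoxy-3-silyloxybutadiene (Ar-C2 to Ar-C5) and a C14 propiolate (Ar-C1, Ar-C6).
- **Key disconnection:** thermal type 2 intramolecular Diels–Alder reaction of diene–ynoate 26 with loss of methanol forms Ar-C1–Ar-C2 and Ar-C5–Ar-C6, closing benzene ring and macrolactone together; fluoride then gives the target.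
- **Diene unit:** the C1–diene bond comes from Negishi coupling of a C1 alkylzinc with (Z)-3-iodo-4-methoxybut-3-en-2-one. This fixes the diene regiochemistry, which formylation of a C1-homologated methyl ketone would not (it would go to the methyl group).
- **Side chain:** C12–C13 by enolate alkylation with a C12 allylic bromide; C14 by Corey–Bakshi–Shibata reduction; C10–C11 oxirane by Shi epoxidation; propiolate by Steglich esterification.
- **Ring A (formed first):** enantioselective bromonium cyclization of a farnesol-derived triene (C1 tert-butyl carbonate, C10=C11 as enoate) to a trans cyclic carbonate, then anti elimination of the equatorial C3–OH to the methylene. Ring order: ring A, oxirane, then arene and lactone in one step.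

Key step: step 19

Assumption: diterpene numbering is used (C1 benzylic CH2, C2–C7 ring A with C3 methylene, C6 Br and C7 quaternary, C10–C11 oxirane, C14 ester carbon, C15 carbinol; Ar-C1 to Ar-C6 from the carboxyl carbon), and the catalyst antipodes named in steps 5, 15 and 16 are those expected to give the stated configurations.

## Route

Step 1
Reactants: 1 (2E,6E)-farnesol
Product: 2 (2E,6E)-farnesyl tert-butyl carbonate
Conditions: n-BuLi, THF, −78 °C; Boc2O, −78 → 0 °C
Reagents that add atoms: di-tert-butyl dicarbonate, CC(C)(C)OC(=O)OC(=O)OC(C)(C)C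
Why: O-acylation of the lithium alkoxide gives the allylic carbonate, which later deactivates C2=C3 towards bromine and serves as the internal oxygen nucleophile for the C3 cation.

Step 2
Reactants: 2 farnesyl tert-butyl carbonate
Product: 4 10,11-epoxyfarnesyl tert-butyl carbonate (racemic at C10), via bromohydrin 3 (not isolated)
Conditions: NBS, THF–H2O, 0 °C; crude, then DBU, CH2Cl2, rt
Reagents that add atoms: water, O (the epoxide oxygen; the bromine from N-bromosuccinimide, O=C1CCC(=O)N1Br, is lost again in the ring closure)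
Why: bromohydrin formation in aqueous THF should favour the exposed terminal alkene (C2=C3 is deactivated by the carbonate), and base-induced Williamson closure gives the epoxide, whose racemic C10 center is excised in step 3.

Step 3
Reactants: 4 10,11-epoxyfarnesyl tert-butyl carbonate
Product: 5 (4E,8E)-10-(tert-butoxycarbonyloxy)-4,8-dimethyldeca-4,8-dienal (C10 aldehyde)
Conditions: HIO4·2H2O, THF–Et2O, 0 °C
Reagents that add atoms: none
Why: periodic acid opens the epoxide and cleaves the resulting glycol (oxidative glycol cleavage) to the C10 aldehyde and acetone without touching the trisubstituted alkenes or the carbonate.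

Step 4
Reactants: 5 C10 aldehyde; 6 methyl 2-(triphenylphosphoranylidene)propanoate
Product: 7 methyl (2E,6E,10E)-12-(tert-butoxycarbonyloxy)-2,6,10-trimethyldodeca-2,6,10-trienoate (C10=C11 enoate, C12 ester)
Conditions: PhMe, 80 °C
Reagents that add atoms: ylide 6, COC(=O)C(C)=P(c1ccccc1)(c1ccccc1)c1ccccc1
Why: Wittig olefination with the stabilized, α-branched ylide should give the (E)-2-methyl enoate, which supplies C11, its methyl and C12 and makes C10=C11 inert to electrophilic bromine.

Step 5
Reactants: 7 triene carbonate ester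
Product: 8 trans-fused ring A bromo cyclic carbonate (C1–O–CO–O–C3; 2R,3S,6S,7S; Br, C1 and C8 equatorial, C7-methyl and C3-methyl axial)
Conditions: 1,3-dibromo-5,5-dimethylhydantoin (0.55 equiv), (R)-3,3′-bis(2,4,6-triisopropylphenyl)-1,1′-binaphthyl-2,2′-diyl N-(trifluoromethylsulfonyl)thiophosphoramide (10 mol %), PhMe–CH2Cl2, −78 °C
Reagents that add atoms: 1,3-dibromo-5,5-dimethylhydantoin, CC1(C)N(Br)C(=O)N(Br)C1=O
Why: Proposed new method: the sulfur Lewis base of the chiral catalyst should carry Br+ to the Si face of C6 of the only electron-rich alkene (C2=C3 is deactivated by the allylic carbonate, C10=C11 by the ester), the bromonium ion is opened anti at C7 by C2 through a chair that places C1 and C8 equatorial, and the carbonate carbonyl oxygen captures the C3 cation anti across the (2E)-alkene with loss of isobutene, so that C6 is set by the catalyst and C7, C2 and C3 by the anti, chair-controlled additions; the closest known reaction types are the chiral Lewis-base-catalysed enantioselective bromonium cyclization of arene-terminated geranyl systems with the same bromine source and the racemic bromonium cyclization of geranyl tert-butyl carbonates to cyclic bromocarbonates.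

Step 6
Reactants: 8 bromo cyclic carbonate
Product: 9 ring A 1,3-diol (C1 primary OH, C3 tertiary equatorial OH)
Conditions: K2CO3 (cat.), MeOH, rt
Reagents that add atoms: none
Why: base-catalysed transesterification removes the carbonate as dimethyl carbonate, while the methyl enoate and the hindered secondary bromide are inert.

Step 7
Reactants: 9 ring A 1,3-diol
Product: 10 C1 iodide with C3 tertiary alcohol
Conditions: I2, PPh3, imidazole, PhMe–MeCN, 0 → 60 °C
Reagents that add atoms: iodine, II
Why: Appel-type iodination is selective for the primary hydroxyl because the tertiary alcohol cannot form a displaceable oxyphosphonium ion, and the iodide both masks C1 and prepares it as the later nucleophile.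

Step 8
Reactants: 10 iodo alcohol
Product: 11 C1 iodide with the C3 exocyclic methylene
Conditions: SOCl2, pyridine, CH2Cl2, −78 → −40 °C
Reagents that add atoms: none
Why: pyridine-induced anti (E2) elimination of the chlorosulfite of an equatorial tertiary alcohol finds anti-periplanar hydrogens only on the axial methyl group (the ring bonds, not ring hydrogens, are anti to the C3–O bond), so the exocyclic alkene should predominate.

Step 9
Reactants: 11 iodo enoate
Product: 12 C12 allylic alcohol
Conditions: i-Bu2AlH, CH2Cl2, −78 °C; aq. KNaC4H4O6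
Reagents that add atoms: none
Why: 1,2-reduction of the enoate with diisobutylaluminium hydride at low temperature gives the (E)-allylic alcohol and leaves the alkyl iodide, the bromide and the methylene untouched.

Step 10
Reactants: 12 allylic alcohol
Product: 13 C12 allylic bromide
Conditions: CBr4, PPh3, 2,6-lutidine, CH2Cl2, 0 °C
Reagents that add atoms: carbon tetrabromide, BrC(Br)(Br)Br
Why: Appel bromination converts the primary allylic alcohol into the bromide under neutral conditions without allylic transposition.

Step 11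
Reactants: 14 3-hydroxy-3-methylbutan-2-one
Product: 15 3-methyl-3-(triethylsilyloxy)butan-2-one
Conditions: Et3SiOTf, 2,6-lutidine, CH2Cl2, −78 → 0 °C
Reagents that add atoms: triethylsilyl triflate, CC[Si](CC)(CC)OS(=O)(=O)C(F)(F)F
Why: silyl triflate with a hindered pyridine base silylates the tertiary hydroxyl, giving the C13–C15 building block with only one enolizable position.

Step 12
Reactants: 13 allylic bromide; 15 silyloxy ketone
Product: 17 C14 ketone (C1 iodide, C15 triethylsilyl ether), via lithium enolate 16 (not isolated)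
Conditions: LiN(i-Pr)2, THF, −78 °C (15, 2 equiv); then 13, DMPU, −78 → −30 °C
Reagents that add atoms: 3-methyl-3-(triethylsilyloxy)butan-2-one 15 (as enolate 16), CC(=O)C(C)(C)O[Si](CC)(CC)CC
Why: SN2 alkylation of the kinetic methyl-ketone enolate by the primary allylic bromide forms C12–C13, the hindered primary iodide and secondary bromide being far slower electrophiles.

Step 13
Reactants: 18 (E)-4-methoxybut-3-en-2-one
Product: 19 (Z)-3-iodo-4-methoxybut-3-en-2-one
Conditions: I2, pyridine, CH2Cl2, 0 °C → rt
Reagents that add atoms: iodine, II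
Why: α-iodination of the vinylogous ester (electrophilic attack at the nucleophilic α-carbon, then loss of a proton) gives the vinyl iodide with the methoxy group still trans to the acetyl group.

Step 14
Reactants: 17 C1 iodide C14 ketone; 19 iodo enone
Product: 21 (E)-methoxymethylene ketone at C1 (ring A–CH2–C(=CHOMe)–COCH3), via C1 alkylzinc iodide 20 (not isolated)
Conditions: Zn dust (activated with BrCH2CH2Br, Me3SiCl), LiCl, THF, 35 °C; then 19, Pd2(dba)3 (2.5 mol %), P(2-furyl)3 (10 mol %), THF, 25 °C
Reagents that add atoms: (Z)-3-iodo-4-methoxybut-3-en-2-one 19, CO/C=C(\I)C(C)=O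
Why: zinc inserts into the primary C–I bond in preference to the hindered secondary C–Br bond and tolerates the ketone, and Negishi coupling with the α-iodo enone proceeds with retention of alkene geometry, placing the diene precursor on C1 with unambiguous regiochemistry.

Step 15
Reactants: 21 diketone
Product: 22 (14S)-alcohol
Conditions: (R)-1-methyl-3,3-diphenyltetrahydro-1H,3H-pyrrolo[1,2-c][1,3,2]oxazaborole (0.5 equiv), catecholborane, PhMe, −78 → −40 °C
Reagents that add atoms: none
Why: Corey–Bakshi–Shibata reduction differentiates the bulky C(CH3)2OSiEt3 group from the CH2 chain so that the (R)-catalyst should deliver hydride to give the 14S alcohol, while catecholborane spares the alkenes and the much less electrophilic vinylogous ester carbonyl.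

Step 16
Reactants: 22 (14S)-alcohol
Product: 23 (10S,11S)-epoxy (14S)-alcohol
Conditions: 1,2:4,5-di-O-isopropylidene-β-L-erythro-2,3-hexodiulo-2,6-pyranose (0.3 equiv), 2KHSO5·KHSO4·K2SO4, K2CO3, Bu4NHSO4, MeCN–CH2(OMe)2, aq. Na2B4O7 buffer (pH 10.5), 0 °C
Reagents that add atoms: potassium peroxymonosulfate, [K+].OOS(=O)(=O)[O-]
Why: Shi epoxidation with the L-fructose-derived ketone should give the 10S,11S oxirane through the spiro transition state, and the electrophilic dioxirane prefers the trisubstituted C10=C11 over the hindered 1,1-disubstituted methylene and the acceptor-substituted enol ether.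

Step 17
Reactants: 23 epoxy alcohol; 24 propiolic acid
Product: 25 C14 propiolate ester
Conditions: DCC, DMAP (5 mol %), CH2Cl2, −20 °C, acid added last and slowly
Reagents that add atoms: propiolic acid 24, C#CC(=O)O
Why: Steglich esterification acylates the secondary C14 hydroxyl with retention, and keeping the carbodiimide in excess over free acid at low temperature avoids acid-induced attack of the hydroxyl on the oxirane.

Step 18
Reactants: 25 propiolate methoxymethylene ketone
Product: 26 (E)-1-methoxy-2-alkyl-3-(tert-butyldimethylsilyloxy)buta-1,3-diene tethered to the C14 propiolate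
Conditions: t-BuMe2SiOTf, i-Pr2NEt, Et2O, −78 → −20 °C; filtered through basic alumina, used crude
Reagents that add atoms: tert-butyldimethylsilyl triflate, CC(C)(C)[Si](C)(C)OS(=O)(=O)C(F)(F)F
Why: soft enolization of the methyl ketone (O-silylation, then deprotonation by the hindered amine) gives the 2-silyloxydiene, and the hindered, weakly nucleophilic base and low temperature are chosen to spare the ynoate, the oxirane and the tertiary silyl ether.

Step 19
Reactants: 26 diene–propiolate
Product: 28 bromophycolide F aryl tert-butyldimethylsilyl, C15 triethylsilyl bis-ether, via methoxycyclohexadiene cycloadduct 27 (not isolated)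
Conditions: PhMe (0.5 mM), 2,6-di-tert-butyl-4-methylpyridine (0.2 equiv), 110 °C, sealed, silylated glassware
Reagents that add atoms: none
Why: Proposed new method: a thermal normal-demand [4+2] cycloaddition joins the nucleophilic CH2 terminus of the silyloxydiene (Ar-C5) to the propiolate β-carbon (Ar-C6) and the methoxy-bearing terminus (Ar-C2) to the α-carbon (Ar-C1), and the bridged cyclohexa-1,4-diene 27 then loses methanol by 1,4-elimination to become aromatic; the closest known reaction types are the intermolecular cycloaddition–aromatization of 1-methoxy-3-silyloxybutadienes with propiolate esters to 4-hydroxybenzoates and arene-forming intramolecular Diels–Alder closures of cyclophanes. The six-membered ring closes by the concerted cycloaddition, and the 15-membered lactone closes in the same event as a type 2 (tether on diene C-2) intramolecular Diels–Alder macrocyclization in the 1,3-bridging mode. No lasting stereocenter is made, since the methoxy-bearing sp3 carbon of 27 is destroyed on aromatization, and the six existing centers are remote from the reacting atoms. The step needs regioselectivity (alkyl meta and oxygen para to the carboxyl), which the donor pattern of the diene and the shorter 1,3-bridging tether both demand. It also needs ring closure to beat oligomerization, which high dilution and the irreversible aromatization should secure. Bromide, oxirane, methylene and silyl ethers meet only buffered neutral heat.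

Step 20
Reactants: 28 bis-silyl ether
Product: 29 bromophycolide F
Conditions: Bu4NF, AcOH (1:1), THF, 0 °C → rt
Reagents that add atoms: none
Why: buffered fluoride cleaves the aryl silyl ether and the tertiary triethylsilyl ether by attack at silicon without opening the oxirane or the lactone.

## Compound list

1 | (2E,6E)-farnesol | OC/C=C(\C)CC/C=C(\C)CCC=C(C)C | starting material
2 | (2E,6E)-farnesyl tert-butyl carbonate | CC(C)(C)OC(=O)OC/C=C(\C)CC/C=C(\C)CCC=C(C)C | intermediate
3 | 10-bromo-11-hydroxy-10,11-dihydrofarnesyl tert-butyl carbonate (racemic at C10) | CC(C)(C)OC(=O)OC/C=C(\C)CC/C=C(\C)CCC(Br)C(C)(C)O | intermediate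
4 | 10,11-epoxyfarnesyl tert-butyl carbonate (racemic at C10) | CC(C)(C)OC(=O)OC/C=C(\C)CC/C=C(\C)CCC1OC1(C)C | intermediate
5 | (4E,8E)-10-(tert-butoxycarbonyloxy)-4,8-dimethyldeca-4,8-dienal | CC(C)(C)OC(=O)OC/C=C(\C)CC/C=C(\C)CCC=O | intermediate
6 | methyl 2-(triphenylphosphoranylidene)propanoate | COC(=O)C(C)=P(c1ccccc1)(c1ccccc1)c1ccccc1 | starting material
7 | methyl (2E,6E,10E)-12-(tert-butoxycarbonyloxy)-2,6,10-trimethyldodeca-2,6,10-trienoate | CC(C)(C)OC(=O)OC/C=C(\C)CC/C=C(\C)CC/C=C(\C)C(=O)OC | intermediate
8 | trans-fused ring A bromo cyclic carbonate (2R,3S,6S,7S) with C8–C12 enoate chain | O=C1OC[C@@H]2[C@@](C)(O1)CC[C@H](Br)[C@@]2(C)CC/C=C(\C)C(=O)OC | intermediate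
9 | ring A 1,3-diol (C1 OH, C3 OH) | OC[C@@H]1[C@@](C)(O)CC[C@H](Br)[C@@]1(C)CC/C=C(\C)C(=O)OC | intermediate
10 | C1 iodide, C3 tertiary alcohol | IC[C@@H]1[C@@](C)(O)CC[C@H](Br)[C@@]1(C)CC/C=C(\C)C(=O)OC | intermediate
11 | C1 iodide, C3 methylene, C12 methyl ester | IC[C@@H]1C(=C)CC[C@H](Br)[C@@]1(C)CC/C=C(\C)C(=O)OC | intermediate
12 | C1 iodide, C12 allylic alcohol | IC[C@@H]1C(=C)CC[C@H](Br)[C@@]1(C)CC/C=C(\C)CO | intermediate
13 | C1 iodide, C12 allylic bromide | IC[C@@H]1C(=C)CC[C@H](Br)[C@@]1(C)CC/C=C(\C)CBr | intermediate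
14 | 3-hydroxy-3-methylbutan-2-one | CC(=O)C(C)(C)O | starting material
15 | 3-methyl-3-(triethylsilyloxy)butan-2-one | CC(=O)C(C)(C)O[Si](CC)(CC)CC | intermediate
16 | lithium enolate of 15 | [Li+].[O-]C(=C)C(C)(C)O[Si](CC)(CC)CC | intermediate
17 | C1 iodide, C14 ketone, C15 triethylsilyl ether | IC[C@@H]1C(=C)CC[C@H](Br)[C@@]1(C)CC/C=C(\C)CCC(=O)C(C)(C)O[Si](CC)(CC)CC | intermediate
18 | (E)-4-methoxybut-3-en-2-one | CO/C=C/C(C)=O | starting material
19 | (Z)-3-iodo-4-methoxybut-3-en-2-one | CO/C=C(\I)C(C)=O | intermediate
20 | C1 alkylzinc iodide derived from 17 | I[Zn]C[C@@H]1C(=C)CC[C@H](Br)[C@@]1(C)CC/C=C(\C)CCC(=O)C(C)(C)O[Si](CC)(CC)CC | intermediate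
21 | (E)-methoxymethylene ketone at C1, C14 ketone | CO/C=C(\C[C@@H]1C(=C)CC[C@H](Br)[C@@]1(C)CC/C=C(\C)CCC(=O)C(C)(C)O[Si](CC)(CC)CC)C(C)=O | intermediate
22 | (14S)-alcohol | CO/C=C(\C[C@@H]1C(=C)CC[C@H](Br)[C@@]1(C)CC/C=C(\C)CC[C@H](O)C(C)(C)O[Si](CC)(CC)CC)C(C)=O | intermediate
23 | (10S,11S)-epoxy (14S)-alcohol | CO/C=C(\C[C@@H]1C(=C)CC[C@H](Br)[C@@]1(C)CC[C@@H]2O[C@@]2(C)CC[C@H](O)C(C)(C)O[Si](CC)(CC)CC)C(C)=O | intermediate
24 | propiolic acid | C#CC(=O)O | starting material
25 | C14 propiolate of 23 | CO/C=C(\C[C@@H]1C(=C)CC[C@H](Br)[C@@]1(C)CC[C@@H]2O[C@@]2(C)CC[C@@H](C(C)(C)O[Si](CC)(CC)CC)OC(=O)C#C)C(C)=O | intermediate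
26 | (E)-1-methoxy-2-alkyl-3-(tert-butyldimethylsilyloxy)butadiene tethered to the C14 propiolate | CO/C=C(C[C@@H]1C(=C)CC[C@H](Br)[C@@]1(C)CC[C@@H]2O[C@@]2(C)CC[C@@H](C(C)(C)O[Si](CC)(CC)CC)OC(=O)C#C)/C(=C)O[Si](C)(C)C(C)(C)C | intermediate
27 | bridged methoxycyclohexa-1,4-diene cycloadduct (epimers at the methoxy carbon) | C=C1CC[C@H](Br)[C@@]2(C)CC[C@@H]3O[C@@]3(C)CC[C@@H](C(C)(C)O[Si](CC)(CC)CC)OC(=O)C3=CCC(O[Si](C)(C)C(C)(C)C)=C(C3OC)C[C@H]12 | intermediate
28 | bromophycolide F aryl tert-butyldimethylsilyl, C15 triethylsilyl bis-ether | C=C1CC[C@H](Br)[C@@]2(C)CC[C@@H]3O[C@@]3(C)CC[C@@H](C(C)(C)O[Si](CC)(CC)CC)OC(=O)c3ccc(O[Si](C)(C)C(C)(C)C)c(c3)C[C@H]12 | intermediate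
29 | bromophycolide F | C=C1CC[C@H](Br)[C@@]2(C)CC[C@@H]3O[C@@]3(C)CC[C@@H](C(C)(C)O)OC(=O)c3ccc(O)c(c3)C[C@H]12 | target

## Step count and risks

Total: 20 steps. Longest linear sequence: 18 steps from farnesol (steps 1–10, 12, 14–20); steps 11 and 13 are one-step preparations of coupling partners.

**Step 19 (most at risk).** The flexible tether does not preorganize diene and ynoate, so intermolecular cycloaddition, ene reaction with the methylene or hydrolysis of the silyl dienol ether may outrun ring closure. The fallback builds the arene intermolecularly and closes the lactone by known macrolactonization: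
- It sets out from epoxy alcohol 23, whose C14 hydroxyl is protected with allyl chloroformate and pyridine as the allyl carbonate F1.
- Silylation as in step 18 gives the silyloxydiene F2.
- Heating F2 with excess allyl propiolate in toluene (the known intermolecular cycloaddition–aromatization) gives the allyl 3-alkyl-4-silyloxybenzoate F3.
- Pd(PPh3)4 and morpholine remove the allyl ester and the allyl carbonate together to give the seco acid F4.
- Yamaguchi macrolactonization (2,4,6-trichlorobenzoyl chloride, Et3N, then DMAP in toluene at high dilution) returns to the route at 28.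

**Step 5.** Bromine transfer may show poor facial selectivity, uncatalysed background bromination may erode it, or bromine may exchange between alkenes. The fallback uses a known racemic cyclization and a resolution:
- It sets out from triene 7, which is cyclized with Et2SBr·SbCl5Br in MeNO2 at −25 °C to the racemic cyclic carbonate F5.
- Methanolysis as in step 6 gives the racemic diol F6.
- The primary hydroxyl is esterified with (S)-2-methoxy-2-phenylacetic acid (DCC, DMAP) to the diastereomeric esters, the (S)-O-methylmandelate of 9 F7 and the (S)-O-methylmandelate of the enantiomer of 9 F8, which are separated by chromatography.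
- Methanolysis of F7 (K2CO3, MeOH) returns to the route at 9.

**Step 18.** The terminal ynoate may be lost to conjugate addition of the amine or to C-silylation of the alkyne during enol silylation. The fallback carries the alkyne as its silyl derivative:
- It sets out from epoxy alcohol 23, which is esterified with 3-(trimethylsilyl)propiolic acid (DCC, DMAP) to the silylpropiolate F9.
- Silylation gives the diene F10, which lacks the acidic alkyne hydrogen and has a shielded β-carbon.
- The same thermal ring closure (xylene, 140 °C) gives the macrolactone F11 carrying a trimethylsilyl group at Ar-C6.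
- Excess Bu4NF removes both silyl ethers and, ortho to the ester, the aryl trimethylsilyl group by ipso-protodesilylation, returning to the route at 29.

## Further compounds

F1 | step 19 | C14 allyl carbonate of epoxy alcohol 23 | CO/C=C(\C[C@@H]1C(=C)CC[C@H](Br)[C@@]1(C)CC[C@@H]2O[C@@]2(C)CC[C@@H](C(C)(C)O[Si](CC)(CC)CC)OC(=O)OCC=C)C(C)=O
F2 | step 19 | tert-butyldimethylsilyl dienol ether of F1 | CO/C=C(C[C@@H]1C(=C)CC[C@H](Br)[C@@]1(C)CC[C@@H]2O[C@@]2(C)CC[C@@H](C(C)(C)O[Si](CC)(CC)CC)OC(=O)OCC=C)/C(=C)O[Si](C)(C)C(C)(C)C
F3 | step 19 | allyl 3-alkyl-4-(tert-butyldimethylsilyloxy)benzoate with C14 allyl carbonate | C=CCOC(=O)c1ccc(O[Si](C)(C)C(C)(C)C)c(C[C@@H]2C(=C)CC[C@H](Br)[C@@]2(C)CC[C@@H]3O[C@@]3(C)CC[C@@H](C(C)(C)O[Si](CC)(CC)CC)OC(=O)OCC=C)c1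
F4 | step 19 | seco acid (free C14 hydroxyl, aryl silyl ether, C15 triethylsilyl ether) | OC(=O)c1ccc(O[Si](C)(C)C(C)(C)C)c(C[C@@H]2C(=C)CC[C@H](Br)[C@@]2(C)CC[C@@H]3O[C@@]3(C)CC[C@H](O)C(C)(C)O[Si](CC)(CC)CC)c1
F5 | step 5 | racemic ring A bromo cyclic carbonate (8 and its enantiomer) | O=C1OC[C@@H]2[C@@](C)(O1)CC[C@H](Br)[C@@]2(C)CC/C=C(\C)C(=O)OC.O=C1OC[C@H]2[C@](C)(O1)CC[C@@H](Br)[C@]2(C)CC/C=C(\C)C(=O)OC
F6 | step 5 | racemic ring A 1,3-diol (9 and its enantiomer) | OC[C@@H]1[C@@](C)(O)CC[C@H](Br)[C@@]1(C)CC/C=C(\C)C(=O)OC.OC[C@H]1[C@](C)(O)CC[C@@H](Br)[C@]1(C)CC/C=C(\C)C(=O)OC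
F7 | step 5 | (S)-O-methylmandelate of 9 | CO[C@H](C(=O)OC[C@@H]1[C@@](C)(O)CC[C@H](Br)[C@@]1(C)CC/C=C(\C)C(=O)OC)c1ccccc1
F8 | step 5 | (S)-O-methylmandelate of the enantiomer of 9 | CO[C@H](C(=O)OC[C@H]1[C@](C)(O)CC[C@@H](Br)[C@]1(C)CC/C=C(\C)C(=O)OC)c1ccccc1
F9 | step 18 | C14 3-(trimethylsilyl)propiolate of 23 | CO/C=C(\C[C@@H]1C(=C)CC[C@H](Br)[C@@]1(C)CC[C@@H]2O[C@@]2(C)CC[C@@H](C(C)(C)O[Si](CC)(CC)CC)OC(=O)C#C[Si](C)(C)C)C(C)=O
F10 | step 18 | tert-butyldimethylsilyl dienol ether of F9 | CO/C=C(C[C@@H]1C(=C)CC[C@H](Br)[C@@]1(C)CC[C@@H]2O[C@@]2(C)CC[C@@H](C(C)(C)O[Si](CC)(CC)CC)OC(=O)C#C[Si](C)(C)C)/C(=C)O[Si](C)(C)C(C)(C)C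
F11 | step 18 | macrolactone bis-silyl ether with Ar-C6 trimethylsilyl group | C=C1CC[C@H](Br)[C@@]2(C)CC[C@@H]3O[C@@]3(C)CC[C@@H](C(C)(C)O[Si](CC)(CC)CC)OC(=O)c3c([Si](C)(C)C)cc(O[Si](C)(C)C(C)(C)C)c(c3)C[C@H]12
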